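**Plan**

1. Cuts, in retrosynthetic order: the three ArO–CH2Ph bonds (made last in reverse, i.e. removed in the final step); then the C4–C5 bond of the undecan-4-yl chain together with its O–C4 bond, which takes the hindered salicylate ester apart into an aroyl bromide, butanal and a hept-6-enyl arene; then the like C8–C9 bond of the 9-acetoxydodecyl chain; then the aryl–carboxyl bond and the two ArCH2–CH2 bonds.
2. Enabling feature: C4 of the undecan-4-yl chain is a CH that carries the benzoate oxygen, so it is the C=O carbon of butanal after 1,2-addition of an acyl bromide (a 1-bromoalkyl ester whose carbonyl oxygen can chelate nickel). Its neighbour C5 is an unbranched CH2, i.e. the terminal carbon of a 1-alkene; C9/C8 of the acetoxy chain repeat the pattern.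
3. Forward: both benzene rings are bought as 3,5-dioxygenated benzyl bromides and receive their ω-alkenyl chains by Cu-catalysed coupling. A Ni–H coupling builds the acetate end; formylation, ortho-demethylation, benzylation and oxidation give the acid. The acid bromide, butanal and the second olefin are then joined in one flask, and hydrogenolysis ends the route.
4. Stereochemistry: both (R) carbinol centres come from catalyst-controlled, enantioconvergent nickel couplings with one enantiomer of a chiral bis(oxazoline) ligand; no later step touches them.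

Key step: step 9

Assumption: L* is the enantiomer of a C2-symmetric bis(oxazoline) ligand that delivers the (R) ester; which antipode this is has to be fixed in a model coupling. The same enantiomer is taken to serve steps 2 and 9, because both carbinol carbons carry the same three groups (acyloxy, n-propyl, unbranched long alkyl).

**Route**

Step 1
Reactants: 1 3,5-dimethoxybenzyl bromide; 2 7-bromohept-1-ene
Product: 4 1,3-dimethoxy-5-(oct-7-en-1-yl)benzene, via hept-6-enylmagnesium bromide 3 (not isolated)
Conditions: 2, Mg, THF, rt; then 1, Li2CuCl4 (cat.), THF, −78 °C to 0 °C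
Reagents that add atoms: none
Why: Kochi-type copper-catalysed sp3–sp3 coupling of a primary alkyl Grignard reagent with a benzylic bromide is fast at low temperature and should outrun Wurtz homocoupling, and the terminal alkene is inert.

Step 2
Reactants: 4 1,3-dimethoxy-5-(oct-7-en-1-yl)benzene; 5 butanal
Product: 7 (4R)-12-(3,5-dimethoxyphenyl)dodecan-4-yl acetate, via 1-bromobutyl acetate 6 (not isolated)
Conditions: 5, AcBr (1.5 equiv each), neat, 0 °C to rt; then 4, NiBr2·glyme (10 mol %), L* (12 mol %), (EtO)3SiH, K3PO4·H2O, Et2O, rt
Reagents that add atoms: acetyl bromide, CC(=O)Br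
Why: Nickel hydride-catalysed enantioconvergent hydroalkylation of a terminal olefin with a racemic 1-bromoalkyl ester (four-component aldehyde/acyl bromide/olefin/hydrosilane coupling): the linear alkyl–nickel from anti-Markovnikov Ni–H insertion couples with the α-acetoxy radical, and the chiral ligand sets the (R) centre under catalyst control.

Step 3
Reactants: 7 (4R)-12-(3,5-dimethoxyphenyl)dodecan-4-yl acetate
Product: 9 (4R)-12-(2-formyl-3,5-dimethoxyphenyl)dodecan-4-yl acetate, via aryl iminium chloride 8 (not isolated)
Conditions: POCl3, DMF, 0 °C to 70 °C; then H2O, 0 °C to rt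
Reagents that add atoms: N,N-dimethylformamide, CN(C)C=O; water, O
Why: Vilsmeier–Haack formylation of a 1-alkyl-3,5-dimethoxybenzene should go to the ring position ortho to the chain and para to a methoxy group (two equivalent sites by symmetry, the site between the methoxy groups being more hindered), and the acetate is inert to the reagent.

Step 4
Reactants: 9 (4R)-12-(2-formyl-3,5-dimethoxyphenyl)dodecan-4-yl acetate
Product: 10 (4R)-12-(2-formyl-3-hydroxy-5-methoxyphenyl)dodecan-4-yl acetate
Conditions: BCl3 (2 equiv), CH2Cl2, −78 °C to −20 °C; then H2O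
Reagents that add atoms: none
Why: Chelation-controlled Lewis acid demethylation: BCl3 bound to the aldehyde oxygen should cleave only the methoxy group ortho to it through a six-membered boron chelate, leaving the para methoxy group and, at low temperature, the secondary acetate.

Step 5
Reactants: 10 (4R)-12-(2-formyl-3-hydroxy-5-methoxyphenyl)dodecan-4-yl acetate
Product: 11 (4R)-12-[3-(benzyloxy)-2-formyl-5-methoxyphenyl]dodecan-4-yl acetate
Conditions: BnBr, K2CO3, DMF, 50 °C
Reagents that add atoms: benzyl bromide, BrCc1ccccc1
Why: Williamson etherification of the hydrogen-bonded phenol with a mild carbonate base, which should not touch the acetate or the non-enolisable aldehyde.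

Step 6
Reactants: 11 (4R)-12-[3-(benzyloxy)-2-formyl-5-methoxyphenyl]dodecan-4-yl acetate
Product: 12 2-[(9R)-9-acetoxydodecyl]-6-(benzyloxy)-4-methoxybenzoic acid
Conditions: NaClO2, NaH2PO4, 2-methyl-2-butene (excess), t-BuOH/THF/H2O, 0 °C to rt
Reagents that add atoms: sodium chlorite, [Na+].[O-]Cl=O
Why: Pinnick oxidation should convert the hindered aryl aldehyde to the acid under buffered conditions, the alkene scavenger removing HOCl so that the electron-rich ring is not chlorinated, while esters and benzyl ether are stable.

Step 7
Reactants: 12 2-[(9R)-9-acetoxydodecyl]-6-(benzyloxy)-4-methoxybenzoic acid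
Product: 13 2-[(9R)-9-acetoxydodecyl]-6-(benzyloxy)-4-methoxybenzoyl bromide
Conditions: (COBr)2, DMF (cat.), CH2Cl2, 0 °C to rt; evaporate, use crude
Reagents that add atoms: oxalyl bromide, O=C(Br)C(=O)Br
Why: Acyl halide formation through the Vilsmeier-type bromoiminium species is mild and gives only gaseous by-products, so the crude acid bromide should be usable directly.

Step 8
Reactants: 14 3,5-bis(benzyloxy)benzyl bromide; 15 6-bromohex-1-ene
Product: 17 1,3-bis(benzyloxy)-5-(hept-6-en-1-yl)benzene, via hex-5-enylmagnesium bromide 16 (not isolated)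
Conditions: 15, Mg, THF, rt; then 14, Li2CuCl4 (cat.), THF, −78 °C to 0 °C
Reagents that add atoms: none
Why: The same Kochi-type copper-catalysed Grignard–benzyl bromide coupling as in step 1, to which aryl benzyl ethers and the terminal alkene are inert.

Step 9
Reactants: 13 2-[(9R)-9-acetoxydodecyl]-6-(benzyloxy)-4-methoxybenzoyl bromide; 5 butanal; 17 1,3-bis(benzyloxy)-5-(hept-6-en-1-yl)benzene
Product: 19 (4R)-11-[3,5-bis(benzyloxy)phenyl]undecan-4-yl 2-[(9R)-9-acetoxydodecyl]-6-(benzyloxy)-4-methoxybenzoate, via 1-bromobutyl aroate 18 (not isolated)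
Conditions: 13, 5 (1.1 equiv), CH2Cl2, 0 °C to rt, evaporate; then 17 (1.3 equiv), NiBr2·glyme (10 mol %), L* (12 mol %), (EtO)3SiH, K3PO4·H2O, Et2O, rt
Reagents that add atoms: none
Why: The aroyl bromide adds across the C=O of butanal to give the racemic 1-bromobutyl ester 18; L*Ni–H, formed from the nickel(II) salt, the hydrosilane and phosphate, inserts the terminal alkene of 17 anti-Markovnikov to a primary alkyl–nickel, bromine abstraction from 18 gives a planar α-acyloxy radical that is captured at nickel, and C(sp3)–C(sp3) reductive elimination joins the carbinol carbon to the chain CH2. The closest known reaction type is the nickel/bis(oxazoline)-catalysed enantioconvergent coupling of racemic 1-bromoalkyl esters, made in the flask from an aldehyde and an acyl bromide, with terminal olefins and a hydrosilane to give esters of dialkyl carbinols. No ring is closed. The new (R) centre is set by the catalyst alone: the ester carbonyl oxygen chelates nickel in a five-membered Ni–C–O–C=O arrangement so that both enantiomers of 18 converge on one product, and the distant (R) acetate centre has no influence. The step needs enantioconvergence, linear regioselectivity and chemoselectivity; the unbranched terminal olefin secures linear insertion, the only C–Br bond present is the activated α-acyloxy one, and aryl benzyl ethers and the acetate are inert to Ni–H and silane at room temperature. The ortho,ortho'-substituents of the aroyl group sit two atoms beyond the coordinating carbonyl, so they should be tolerated and should also shield the ester from attack by base.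

Step 10
Reactants: 19 (4R)-11-[3,5-bis(benzyloxy)phenyl]undecan-4-yl 2-[(9R)-9-acetoxydodecyl]-6-(benzyloxy)-4-methoxybenzoate
Product: 20 5'-methoxy-integracin A, (4R)-11-(3,5-dihydroxyphenyl)undecan-4-yl 2-[(9R)-9-acetoxydodecyl]-6-hydroxy-4-methoxybenzoate
Conditions: H2 (1 atm), 10% Pd/C, EtOAc/EtOH, rt
Reagents that add atoms: none
Why: Catalytic hydrogenolysis should remove the three aryl benzyl ethers; the molecule has no alkene, no benzylic C–O ester bond and no other reducible group, so both esters and both stereocentres stay untouched.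

**Compound list**

1 | 3,5-dimethoxybenzyl bromide | COc1cc(CBr)cc(OC)c1 | starting material
2 | 7-bromohept-1-ene | C=CCCCCCBr | starting material
3 | hept-6-en-1-ylmagnesium bromide | C=CCCCCC[Mg]Br | intermediate
4 | 1,3-dimethoxy-5-(oct-7-en-1-yl)benzene | C=CCCCCCCc1cc(OC)cc(OC)c1 | intermediate
5 | butanal | CCCC=O | starting material
6 | 1-bromobutyl acetate (racemic) | CCCC(Br)OC(C)=O | intermediate
7 | (4R)-12-(3,5-dimethoxyphenyl)dodecan-4-yl acetate | CCC[C@H](CCCCCCCCc1cc(OC)cc(OC)c1)OC(C)=O | intermediate
8 | N-{2-[(9R)-9-acetoxydodecyl]-4,6-dimethoxybenzylidene}-N-methylmethanaminium chloride | CCC[C@H](CCCCCCCCc1cc(OC)cc(OC)c1C=[N+](C)C)OC(C)=O.[Cl-] | intermediate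
9 | (4R)-12-(2-formyl-3,5-dimethoxyphenyl)dodecan-4-yl acetate | CCC[C@H](CCCCCCCCc1cc(OC)cc(OC)c1C=O)OC(C)=O | intermediate
10 | (4R)-12-(2-formyl-3-hydroxy-5-methoxyphenyl)dodecan-4-yl acetate | CCC[C@H](CCCCCCCCc1cc(OC)cc(O)c1C=O)OC(C)=O | intermediate
11 | (4R)-12-[3-(benzyloxy)-2-formyl-5-methoxyphenyl]dodecan-4-yl acetate | CCC[C@H](CCCCCCCCc1cc(OC)cc(OCc2ccccc2)c1C=O)OC(C)=O | intermediate
12 | 2-[(9R)-9-acetoxydodecyl]-6-(benzyloxy)-4-methoxybenzoic acid | CCC[C@H](CCCCCCCCc1cc(OC)cc(OCc2ccccc2)c1C(=O)O)OC(C)=O | intermediate
13 | 2-[(9R)-9-acetoxydodecyl]-6-(benzyloxy)-4-methoxybenzoyl bromide | CCC[C@H](CCCCCCCCc1cc(OC)cc(OCc2ccccc2)c1C(=O)Br)OC(C)=O | intermediate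
14 | 3,5-bis(benzyloxy)benzyl bromide | BrCc1cc(OCc2ccccc2)cc(OCc2ccccc2)c1 | starting material
15 | 6-bromohex-1-ene | C=CCCCCBr | starting material
16 | hex-5-en-1-ylmagnesium bromide | C=CCCCC[Mg]Br | intermediate
17 | 1,3-bis(benzyloxy)-5-(hept-6-en-1-yl)benzene | C=CCCCCCc1cc(OCc2ccccc2)cc(OCc2ccccc2)c1 | intermediate
18 | (1RS)-1-bromobutyl 2-[(9R)-9-acetoxydodecyl]-6-(benzyloxy)-4-methoxybenzoate | CCC[C@H](CCCCCCCCc1cc(OC)cc(OCc2ccccc2)c1C(=O)OC(Br)CCC)OC(C)=O | intermediate
19 | (4R)-11-[3,5-bis(benzyloxy)phenyl]undecan-4-yl 2-[(9R)-9-acetoxydodecyl]-6-(benzyloxy)-4-methoxybenzoate | CCC[C@H](CCCCCCCCc1cc(OC)cc(OCc2ccccc2)c1C(=O)O[C@H](CCC)CCCCCCCc1cc(OCc2ccccc2)cc(OCc2ccccc2)c1)OC(C)=O | intermediate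
20 | 5'-methoxy-integracin A, (4R)-11-(3,5-dihydroxyphenyl)undecan-4-yl 2-[(9R)-9-acetoxydodecyl]-6-hydroxy-4-methoxybenzoate | CCC[C@H](CCCCCCCCc1cc(OC)cc(O)c1C(=O)O[C@H](CCC)CCCCCCCc1cc(O)cc(O)c1)OC(C)=O | target

**Count and risks**

Total step count: 10. Longest linear sequence: 9 steps (steps 1 to 7, then 9 and 10); step 8 is a one-step side branch.

Steps most likely to fail:

Step 9. The hindered, electron-rich aroyl bromide may add slowly or reversibly to butanal, the 1-bromoalkyl ester may be reduced by nickel hydride before it couples, and the twisted ortho,ortho'-substituted aroyl carbonyl may chelate nickel poorly, so that enantio-discrimination drops. Because the two stereocentres are far apart, such a shortfall would appear as a diastereomer mixture that is hard to separate. The fallback sets out from 17 and 12 and comes back at 19. Olefin 17 would be coupled with butanal 5 and acetyl bromide (through 6) as in step 2, but with the enantiomeric ligand, to give (4S)-11-[3,5-bis(benzyloxy)phenyl]undecan-4-yl acetate F1. Methanolysis (K2CO3, MeOH, rt) would give (4S)-11-[3,5-bis(benzyloxy)phenyl]undecan-4-ol F2, whose enantiomeric purity can be checked before the halves are joined. Mitsunobu esterification of F2 with acid 12 (PPh3, DIAD, toluene, 0 °C to rt) would then form the ester C–O bond by SN2 displacement at the carbinol carbon, with inversion to (R), and give 19. In this way the hindered carboxyl carbon is never attacked and no acyl bromide is needed.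

Step 7. Hydrogen bromide may cleave the ortho benzyl ether, or the electron-rich acyl bromide may ionise to an acylium ion and decompose on concentration. The fallback sets out from 12 and comes back at 18 without any acyl halide. Ruthenium-catalysed anti-Markovnikov addition of the acid O–H of 12 across but-1-yne (CCC#C; [Ru(methallyl)2(dppb)] cat., toluene, sealed tube, 60 °C) would give (Z)-but-1-en-1-yl 2-[(9R)-9-acetoxydodecyl]-6-(benzyloxy)-4-methoxybenzoate F3. Markovnikov addition of one equivalent of HBr (from TMSBr/MeOH, CH2Cl2, −78 °C) to the enol ester double bond would then give 18, which enters the nickel coupling of step 9 as written.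

Step 2. Incomplete enantiocontrol in the first nickel coupling would be carried through eight further steps and could not be corrected later. The fallback sets out from 2 (as its Grignard reagent 3) and comes back at 7, taking the stereocentre from the chiral pool. Copper-catalysed opening of commercial (R)-2-propyloxirane (CCC[C@@H]1CO1) by 3 at the CH2 terminus (CuI cat., THF, −30 °C) would give (4R)-dodec-11-en-4-ol F4; the C–O bond at the stereocentre is not broken and the descriptor stays R. Acetylation (Ac2O, pyridine, DMAP, CH2Cl2) would give (4R)-dodec-11-en-4-yl acetate F5. Hydroboration with 9-BBN (THF, rt) would give (4R)-12-(9-borabicyclo[3.3.1]nonan-9-yl)dodecan-4-yl acetate F6, which without isolation would undergo B-alkyl Suzuki–Miyaura coupling with commercial 1-bromo-3,5-dimethoxybenzene (COc1cc(Br)cc(OC)c1; PdCl2(dppf), K3PO4, DMF/THF/H2O, 50 °C) to give 7.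

**Further compounds**

F1 | step 9 | (4S)-11-[3,5-bis(benzyloxy)phenyl]undecan-4-yl acetate | CC(=O)O[C@@H](CCC)CCCCCCCc1cc(OCc2ccccc2)cc(OCc2ccccc2)c1
F2 | step 9 | (4S)-11-[3,5-bis(benzyloxy)phenyl]undecan-4-ol | O[C@@H](CCC)CCCCCCCc1cc(OCc2ccccc2)cc(OCc2ccccc2)c1
F3 | step 7 | (Z)-but-1-en-1-yl 2-[(9R)-9-acetoxydodecyl]-6-(benzyloxy)-4-methoxybenzoate | CCC[C@H](CCCCCCCCc1cc(OC)cc(OCc2ccccc2)c1C(=O)O/C=C\CC)OC(C)=O
F4 | step 2 | (4R)-dodec-11-en-4-ol | CCC[C@H](CCCCCCC=C)O
F5 | step 2 | (4R)-dodec-11-en-4-yl acetate | CCC[C@H](CCCCCCC=C)OC(C)=O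
F6 | step 2 | (4R)-12-(9-borabicyclo[3.3.1]nonan-9-yl)dodecan-4-yl acetate | CCC[C@H](CCCCCCCCB1C2CCCC1CCC2)OC(C)=O
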